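The data were computed with constants of no real substance; scatter was added.

Right-handed substrate ends lower than left-handed substrate in both earlier runs: the south-east run ends at 8 % against 35 %, from equal charges.

all flasks: left-handed substrate 0.24 M; right-handed substrate 0.24 M; gas 20 mM (held)
- south: free catalyst 0.12 mM; added ligand 1 mM; run made earlier
- south-east: free catalyst 0.48 mM; added ligand 1 mM; run made earlier
- flask: free catalyst 0.24 mM; added ligand 1.0 mM; time 40 min

| run | time / min | left-handed substrate / % | right-handed substrate / % |
|---|---|---|---|
| south | 2.00 | 51 | 47 |
| south | 6.00 | 45 | 43 |
| south | 12.0 | 46 | 37 |
| south | 20.0 | 45 | 28 |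
| south | 25.0 | 45 | 25 |
| south | 30.0 | 44 | 24 |
| south-east | 2.50 | 49 | 43 |
| south-east | 4.00 | 47 | 43 |
| south-east | 8.00 | 47 | 33 |
| south-east | 12.0 | 44 | 27 |
| south-east | 20.0 | 36 | 13 |
| south-east | 30.0 | 35 | 8 |

(readings scatter by 1.5 percentage points)

* part of the left-handed substrate and right-handed substrate charged together that has reacted at 40 min
* excess of left-handed product over right-handed product in the product at 40 min
* excess of right-handed substrate over left-handed substrate among what is left of the two at 40 min

- free catalyst is single-handed; left-handed substrate and right-handed substrate are mirror images of each other, charged as a racemate, each of them at the stated concentration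
- at the start none of reagent is dissolved
- the earlier runs were read with a standard deviation of 1.5 percentage points
- steps that have been proposed: reagent + catalyst intermediate B -> free catalyst + right-handed product; reagent + catalyst intermediate A -> free catalyst + left-handed product; gas <-> reagent; 2 free catalyst <-> resting dimer; free catalyst + left-handed substrate <-> catalyst intermediate A; free catalyst + right-handed substrate <-> catalyst intermediate B; free catalyst + added ligand <-> idle complex
- an excess is the difference of the two amounts in percent of their sum
- an excess is below zero if the other one leads

What would the opposite outcome need? Take each substrate's fraction of its own charge left. The south-east run gives 5.14 for the selectivity factor s, the logarithm of that fraction for right-handed substrate over the logarithm for left-handed substrate. If each substrate falls in proportion to itself under one catalyst, both logarithms grow together, so s holds along a run. The mirror-image zero is s = 1, with equal columns, and left-handed substrate leads in going below it. The last south-east readings stand 27 percentage points apart against a scatter of 1.5 points; the last south readings give 5.74.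

The flask's catalyst is twice the south charge and half the south-east one. The reckoning here therefore takes the geometric mean of the two right-handed logarithms and stretches it to 40 min. That leaves 21.3 % of the charge of right-handed substrate, and s then leaves 74.0 % of the charge of left-handed substrate. So c is 52.3 %, eP −50.3 % and eS −55.3 %.

The forecast says 52 %, −52 % and −56 %, on the ground that “Selectivity is therefore about 5 to 6”; its eP differs from the reckoning here by 1.7 points.

The flask gives 54.8 %, −43.5 % and −52.9 %, so eP parts from the forecast.

    reagent + catalyst intermediate B → free catalyst + right-handed product (k = 14000 M⁻¹ min⁻¹)
    reagent + catalyst intermediate A → free catalyst + left-handed product (k = 30000 M⁻¹ min⁻¹)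
    gas ⇌ reagent, rate k3*(csat - [reagent]) (kL = 1.90 min⁻¹)
    2 free catalyst ⇌ resting dimer, settled at all times (K = 3.20 × 10⁵ M⁻¹)
    free catalyst + left-handed substrate ⇌ catalyst intermediate A (K = 1.50 M⁻¹, k = 7500 M⁻¹ min⁻¹)
    free catalyst + right-handed substrate ⇌ catalyst intermediate B (K = 31.0 M⁻¹, k = 4600 M⁻¹ min⁻¹)
    free catalyst + added ligand ⇌ idle complex (K = 17000 M⁻¹, k = 350 M⁻¹ min⁻¹)

At 13.1 min in the flask reagent is used 2.8 times as fast by catalyst intermediate B as by catalyst intermediate A, and at 40.0 min the flask holds unbound 21 % of the charge of right-handed substrate against 69 % of the charge of left-handed substrate, which is s = 4.17 where the south-east reading of 5.14 would have kept 73.8 %. The neighbour flask with 0.0025 M of added ligand reaches c = 44.4 % and keeps 34 % against 77 % of the two charges, which is s = 4.13.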